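The α-methylene-γ-lactone (ring B: C7, C8, O, C12, C11) is closed last, at C7–C11. The precursor is the fully substituted cyclohexane (ring A, C5–C10) whose equatorial C8 oxygen carries a diazophosphonoacetate. A dirhodium carbene at C11 inserts into the equatorial C7–H bond, which lies 1,5 to it and trans to C8–O, so the trans ring fusion and the C7 configuration arise with retention. The phosphonate left on C11 is used in the same flask to attach the exocyclic methylene C13. Ring A comes from an asymmetric conjugate addition and enolate vinylation, followed by two hydride deliveries that set both axial carbinols.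

Key step: step 12

Remark: atom labels follow the elemane skeleton: ring A = C5–C10; C10 carries CH3 and the vinyl group C1=C2; C5 carries C4(=C15H2)–C3; lactone atoms are C11, C12 and exocyclic C13; β is the face of ring A that carries the C10 methyl group, α the opposite face.
Remark: 1, 4, 6, 14 and 16 are taken as commercial; the enantiomer of the phosphoramidite in step 2 is chosen to give the C5 configuration drawn.

Step 1
Reactants: 1 7-methyl-1,4-dioxaspiro[4.5]decan-8-one (racemic)
Product: 3 7-methyl-1,4-dioxaspiro[4.5]dec-6-en-8-one, via trimethylsilyl enol ether 2 (not isolated)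
Conditions: Me3SiCl, Et3N, DMF, 100 °C; then Pd(OAc)2 (10 mol %), O2 (1 atm), DMSO, 25 °C
Reagents that add atoms: none
Why: Saegusa–Ito oxidation of the more substituted (thermodynamic) silyl enol ether should place the double bond between C10 and C5; the racemic centre of 1 is erased and no stereocentre is set.

Step 2
Reactants: 3 7-methyl-1,4-dioxaspiro[4.5]dec-6-en-8-one; 4 isopropenylmagnesium bromide
Product: 5 (6S)-7-methyl-6-(prop-1-en-2-yl)-8-(trimethylsilyloxy)-1,4-dioxaspiro[4.5]dec-7-ene
Conditions: 4 (1.3 equiv, slow addition), CuBr·SMe2 (5 mol %), O,O'-(1,1'-binaphthyl-2,2'-diyl) N,N-bis(1-phenylethyl)phosphoramidite (6 mol %; diastereomer with the axis unlike both benzylic centres; ligand enantiomer chosen for (6S)-5), 2-methyltetrahydrofuran, −78 °C; then Me3SiCl, Et3N, −78 to 0 °C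
Reagents that add atoms: chlorotrimethylsilane C[Si](C)(C)Cl
Why: copper-catalysed asymmetric conjugate addition of a Grignard reagent to an α-methyl cyclic enone with silyl trapping of the magnesium enolate: the chiral copper–phosphoramidite complex selects the enone face so that isopropenyl enters C5 with the configuration drawn, and O-silylation stores the regiodefined C9–C10 enolate.

Step 3
Reactants: 5 (6S)-7-methyl-6-(prop-1-en-2-yl)-8-(trimethylsilyloxy)-1,4-dioxaspiro[4.5]dec-7-ene; 6 phenyl vinyl sulfoxide (racemic)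
Product: 8 10α-vinyl-10β-methyl-5β-isopropenyl ketone ketal (7-methyl-6-(prop-1-en-2-yl)-7-vinyl-1,4-dioxaspiro[4.5]decan-8-one), via γ-keto sulfoxide 7 (not isolated)
Conditions: MeLi, THF, 0 °C; then 6, −78 to 0 °C; aq. NH4Cl; then toluene, 110 °C
Reagents that add atoms: none
Why: the lithium enolate released from 5 undergoes Michael addition to the vinyl sulfoxide (a vinyl cation equivalent) on the face of C10 anti to the neighbouring C5 isopropenyl group, and thermal syn-elimination of benzenesulfenic acid then unveils the vinyl group, which should give the 10α-vinyl-10β-methyl quaternary centre.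

Step 4
Reactants: 8 10α-vinyl-10β-methyl-5β-isopropenyl ketone ketal
Product: 9 2-methyl-3-(prop-1-en-2-yl)-2-vinylcyclohexane-1,4-dione (6,9-dione; vinyl trans to isopropenyl)
Conditions: pyridinium p-toluenesulfonate (cat.), acetone–H2O (10:1), 40 °C
Reagents that add atoms: water O
Why: mild acid hydrolysis of the dioxolane, chosen so that enolisation of the new C6 ketone toward C5 (epimerisation or migration of the isopropenyl double bond into conjugation) stays slow; no stereocentre is formed.

Step 5
Reactants: 9 2-methyl-3-(prop-1-en-2-yl)-2-vinylcyclohexane-1,4-dione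
Product: 10 6β-hydroxy-9-ketone (4-hydroxy-2-methyl-3-(prop-1-en-2-yl)-2-vinylcyclohexan-1-one; OH cis to isopropenyl)
Conditions: LiBH(s-Bu)3 (1.05 equiv), THF, −78 °C; aq. NH4Cl
Reagents that add atoms: none
Why: bulky-hydride reduction in which the C6 carbonyl is far more accessible than the C9 carbonyl next to quaternary C10, and the hydride enters C6 equatorially because the axial path is blocked by the syn-axial C10 methyl, which should give the axial 6β-alcohol cis to the C5 side chain.

Step 6
Reactants: 10 6β-hydroxy-9-ketone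
Product: 11 6β-(triethylsilyloxy)-9-ketone
Conditions: Et3SiOTf, 2,6-lutidine, CH2Cl2, −78 to 0 °C
Reagents that add atoms: triethylsilyl triflate CC[Si](CC)(CC)OS(=O)(=O)C(F)(F)F
Why: silyl ether protection of the hindered axial alcohol with the silyl triflate; O6 stays masked until the last step so that it can neither intercept the carbene nor translactonise, and no stereocentre changes.

Step 7
Reactants: 11 6β-(triethylsilyloxy)-9-ketone
Product: 12 8α-hydroxy-6β-(triethylsilyloxy)-9-ketone
Conditions: KN(SiMe3)2, THF, −78 °C; then 2-(phenylsulfonyl)-3-phenyloxaziridine, −78 °C; aq. NH4Cl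
Reagents that add atoms: 2-(phenylsulfonyl)-3-phenyloxaziridine O=S(=O)(c1ccccc1)N1OC1c1ccccc1
Why: enolate α-hydroxylation with an N-sulfonyloxaziridine (Davis oxidation): only C8 is enolisable, and the oxidant should attack the α face because the β face is shielded by the syn-axial C10 methyl and C6 silyloxy groups, giving the equatorial 8α-alcohol, which is also the thermodynamic epimer.

Step 8
Reactants: 12 8α-hydroxy-6β-(triethylsilyloxy)-9-ketone
Product: 13 8α,9α-diol 6β-triethylsilyl ether
Conditions: LiBH(s-Bu)3 (3 equiv), THF, −78 to −40 °C; aq. NH4Cl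
Reagents that add atoms: none
Why: bulky-hydride reduction of a ketone flanked by a quaternary carbon, which by analogy with 4,4-dimethyl-3-oxo terpenoids should proceed by equatorial attack and give the axial 9α-alcohol cis to the 8α-hydroxyl.

Step 9
Reactants: 13 8α,9α-diol 6β-triethylsilyl ether; 14 diethylphosphonoacetic acid
Product: 15 8α-O-(diethylphosphonoacetyl)-9α-ol
Conditions: 14 (1.05 equiv), N,N'-dicyclohexylcarbodiimide, 4-(dimethylamino)pyridine (5 mol %), CH2Cl2, 0 °C
Reagents that add atoms: none
Why: Steglich esterification in which the equatorial 8-OH should react well ahead of the axial, neopentyl-type 9-OH; no stereocentre is affected.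

Step 10
Reactants: 15 8α-O-(diethylphosphonoacetyl)-9α-ol; 16 angelic acid
Product: 18 9α-angelate 8α-(diethylphosphonoacetate), via mixed anhydride 17 (not isolated)
Conditions: 16, 2,4,6-trichlorobenzoyl chloride, Et3N, toluene, 23 °C; then 15, toluene, 80 °C
Reagents that add atoms: none
Why: Yamaguchi-type esterification through the preformed mixed anhydride, the usual way to acylate hindered alcohols with angelic acid without Z-to-E isomerisation; the C9 configuration is retained.

Step 11
Reactants: 18 9α-angelate 8α-(diethylphosphonoacetate)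
Product: 19 9α-angelate 8α-[diazo(diethoxyphosphoryl)acetate]
Conditions: 4-acetamidobenzenesulfonyl azide, DBU, MeCN, 0 to 23 °C
Reagents that add atoms: 4-acetamidobenzenesulfonyl azide CC(=O)Nc1ccc(cc1)S(=O)(=O)N=[N+]=[N-]
Why: Regitz diazo transfer to the activated methylene of the phosphonoacetate; no stereocentre is involved.

Step 12
Reactants: 19 9α-angelate 8α-[diazo(diethoxyphosphoryl)acetate]
Product: 21 9α-angeloyloxy-6β-(triethylsilyloxy)elema-1,4(15),11(13)-trien-8α,12-olide, via α-phosphono lactone 20 (not isolated)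
Conditions: Rh2(O2CC7H15)4 (2 mol %), CH2Cl2, 40 °C, slow addition of 19; then THF, KOt-Bu (1.1 equiv), paraformaldehyde, 0 °C
Reagents that add atoms: formaldehyde (from paraformaldehyde) C=O
Why: Loss of N2 from 19 at dirhodium gives an electrophilic carbene at C11 that inserts into the C7–H bond through a concerted three-centre transition state; the closest known reaction type is the intramolecular C–H insertion of α-diazo-α-phosphonoacetates to α-phosphono-γ-lactones, followed in the same flask by Horner–Wadsworth–Emmons olefination. Ring B is closed in the 1,5 mode, through a five-membered transition state spanning C11, C12, O, C8 and C7. C7 is set with retention: the carbene held by the equatorial C8 oxygen reaches the equatorial 7β-hydrogen of the chair-locked ring A, so the new C7–C11 bond is trans to C8–O, while C11 forms as an epimer mixture that is erased when the phosphonate anion of 20 condenses with formaldehyde to give C13. The step needs site selectivity for the equatorial C7–H over C9–H and over the axial 7α-H: C9–H carries an acyloxy rather than an activating alkoxy group and is screened by quaternary C10 and its axial methyl, and insertion into the axial 7α-H would force a cis-fused lactone with C11 syn-axial to the 9α-angelate. O6 is silylated so that O–H insertion cannot compete, and the vinyl and isopropenyl groups can reach the carbene only through medium rings.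

Step 13
Reactants: 21 9α-angeloyloxy-6β-(triethylsilyloxy)elema-1,4(15),11(13)-trien-8α,12-olide
Product: 23 6-O-triethylsilyl ether of the target (3-oxo compound), via allylic alcohol 22 (not isolated)
Conditions: SeO2 (0.5 equiv), t-BuOOH (3 equiv), CH2Cl2, 23 °C; then Dess–Martin periodinane, CH2Cl2, 0 °C
Reagents that add atoms: selenium dioxide O=[Se]=O; tert-butyl hydroperoxide CC(C)(C)OO
Why: allylic oxidation of the isopropenyl methyl group by the selenium dioxide ene reaction and [2,3]-shift (methyl preferred over the tertiary C5–H), with the allylic alcohol 22 carried on to the enal by Dess–Martin oxidation; the other alkenes are electron-poor or lack allylic hydrogen, and no stereocentre is touched.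

Step 14
Reactants: 23 6-O-triethylsilyl ether of the target
Product: 24 9α-angeloyloxy-6β-hydroxy-3-oxoelema-1,4(15),11(13)-trien-8α,12-olide (target)
Conditions: HF·pyridine, pyridine, THF, 0 to 23 °C
Reagents that add atoms: none
Why: fluoride-mediated cleavage of the triethylsilyl ether under non-basic conditions, which should free the 6β-hydroxyl without translactonisation, angelate migration or addition to the two Michael acceptors.

Compound list
1 | 7-methyl-1,4-dioxaspiro[4.5]decan-8-one (racemic) | O=C1CCC2(CC1C)OCCO2 | starting material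
2 | 7-methyl-8-(trimethylsilyloxy)-1,4-dioxaspiro[4.5]dec-7-ene | C[Si](C)(C)OC1=C(C)CC2(CC1)OCCO2 | intermediate
3 | 7-methyl-1,4-dioxaspiro[4.5]dec-6-en-8-one | CC1=CC2(CCC1=O)OCCO2 | intermediate
4 | isopropenylmagnesium bromide | CC(=C)[Mg]Br | starting material
5 | (6S)-7-methyl-6-(prop-1-en-2-yl)-8-(trimethylsilyloxy)-1,4-dioxaspiro[4.5]dec-7-ene (C5 of the target set) | CC1=C(O[Si](C)(C)C)CCC2(OCCO2)[C@H]1C(C)=C | intermediate
6 | phenyl vinyl sulfoxide (racemic) | C=CS(=O)c1ccccc1 | starting material
7 | 7-methyl-7-[2-(phenylsulfinyl)ethyl]-6-(prop-1-en-2-yl)-1,4-dioxaspiro[4.5]decan-8-one; sulfinylethyl chain trans to isopropenyl; mixture at sulfur | O=S(CC[C@]1(C)C(=O)CCC2(OCCO2)[C@H]1C(C)=C)c1ccccc1 | intermediate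
8 | 7-methyl-6-(prop-1-en-2-yl)-7-vinyl-1,4-dioxaspiro[4.5]decan-8-one; 10α-vinyl, 10β-methyl, 5β-isopropenyl | C=C[C@]1(C)C(=O)CCC2(OCCO2)[C@H]1C(C)=C | intermediate
9 | 2-methyl-3-(prop-1-en-2-yl)-2-vinylcyclohexane-1,4-dione; vinyl trans to isopropenyl | C=C[C@]1(C)C(=O)CCC(=O)[C@H]1C(C)=C | intermediate
10 | 4-hydroxy-2-methyl-3-(prop-1-en-2-yl)-2-vinylcyclohexan-1-one; 6β-OH cis to isopropenyl, vinyl trans | C=C[C@]1(C)C(=O)CC[C@@H](O)[C@H]1C(C)=C | intermediate
11 | 6β-triethylsilyl ether of 10 | C=C[C@]1(C)C(=O)CC[C@@H](O[Si](CC)(CC)CC)[C@H]1C(C)=C | intermediate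
12 | 8α-hydroxy-6β-(triethylsilyloxy)-9-ketone; 8-OH trans to 6-OSiEt3, cis to vinyl | C=C[C@]1(C)C(=O)[C@H](O)C[C@@H](O[Si](CC)(CC)CC)[C@H]1C(C)=C | intermediate
13 | 8α,9α-diol 6β-triethylsilyl ether; both hydroxyls cis to vinyl | C=C[C@]1(C)[C@H](O)[C@H](O)C[C@@H](O[Si](CC)(CC)CC)[C@H]1C(C)=C | intermediate
14 | diethylphosphonoacetic acid | CCOP(=O)(CC(=O)O)OCC | starting material
15 | 8α-O-(diethylphosphonoacetyl)-9α-ol | C=C[C@]1(C)[C@H](O)[C@H](OC(=O)CP(=O)(OCC)OCC)C[C@@H](O[Si](CC)(CC)CC)[C@H]1C(C)=C | intermediate
16 | angelic acid, (Z)-2-methylbut-2-enoic acid | C/C=C(/C)C(=O)O | starting material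
17 | angelic 2,4,6-trichlorobenzoic anhydride | C/C=C(/C)C(=O)OC(=O)c1c(Cl)cc(Cl)cc1Cl | intermediate
18 | 9α-angelate 8α-(diethylphosphonoacetate) | C=C[C@]1(C)[C@H](OC(=O)/C(C)=C\C)[C@H](OC(=O)CP(=O)(OCC)OCC)C[C@@H](O[Si](CC)(CC)CC)[C@H]1C(C)=C | intermediate
19 | 9α-angelate 8α-[diazo(diethoxyphosphoryl)acetate] | C=C[C@]1(C)[C@H](OC(=O)/C(C)=C\C)[C@H](OC(=O)C(=[N+]=[N-])P(=O)(OCC)OCC)C[C@@H](O[Si](CC)(CC)CC)[C@H]1C(C)=C | intermediate
20 | 11-(diethoxyphosphoryl) trans-fused 8α,12-olide; mixture at C11 | C=C[C@]1(C)[C@H](OC(=O)/C(C)=C\C)[C@@H]2OC(=O)C(P(=O)(OCC)OCC)[C@H]2[C@@H](O[Si](CC)(CC)CC)[C@H]1C(C)=C | intermediate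
21 | 9α-angeloyloxy-6β-(triethylsilyloxy)elema-1,4(15),11(13)-trien-8α,12-olide | C=C[C@]1(C)[C@H](OC(=O)/C(C)=C\C)[C@@H]2OC(=O)C(=C)[C@H]2[C@@H](O[Si](CC)(CC)CC)[C@H]1C(C)=C | intermediate
22 | 3-hydroxy derivative of 21 (allylic alcohol) | C=C[C@]1(C)[C@H](OC(=O)/C(C)=C\C)[C@@H]2OC(=O)C(=C)[C@H]2[C@@H](O[Si](CC)(CC)CC)[C@H]1C(=C)CO | intermediate
23 | 6-O-triethylsilyl ether of the target | C=C[C@]1(C)[C@H](OC(=O)/C(C)=C\C)[C@@H]2OC(=O)C(=C)[C@H]2[C@@H](O[Si](CC)(CC)CC)[C@H]1C(=C)C=O | intermediate
24 | 9α-angeloyloxy-6β-hydroxy-3-oxoelema-1,4(15),11(13)-trien-8α,12-olide | C=C[C@]1(C)[C@H](OC(=O)/C(C)=C\C)[C@@H]2OC(=O)C(=C)[C@H]2[C@@H](O)[C@H]1C(=C)C=O | target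

Total steps: 14. Longest linear sequence: 14 steps (1 to 24).

Steps most likely to fail

Step 12. What may go wrong: the carbene may insert at C9–H or at the axial C7–H, or be consumed by dimerisation or by addition to the C10 vinyl group, so that the trans-fused lactone is not the main product. The fallback sets out from 13 and comes back at 21. Diol 13 is acylated at the equatorial 8-OH with succinimidyl diazoacetate (Et3N, CH2Cl2) to give the 8α-diazoacetate F1. Angeloylation with anhydride 17 as in step 10 gives the diazoacetate angelate F2. The acceptor-only carbene generated from F2 with dirhodium tetraacetamidate, Rh2(NHCOCH3)4 (CH2Cl2, 40 °C), is less electrophilic and more discriminating than the phosphonate-bearing carbene and should insert into the equatorial C7–H to give the saturated trans-lactone F3. Enolisation with LiN(SiMe3)2 and Mannich reaction with Eschenmoser's salt (Me2N=CH2 iodide) gives the Mannich base F4, MeI gives the methiodide F5, and NaHCO3 eliminates trimethylamine to give 21.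

Step 2. What may go wrong: poor facial selectivity, or competing 1,2-addition, when an α-branched alkenyl Grignard reagent meets the hindered α-methyl enone next to the ketal carbon. The fallback sets out from 3 and comes back at 10. The conjugate addition is run without the chiral ligand (4, CuBr·SMe2, Me3SiCl), which gives 5 together with its enantiomer F6. Steps 3 to 5 then give, besides 7 to 10, the enantiomeric sulfoxide adduct F7, the enantiomeric vinyl ketone F8, the enantiomeric diketone F9 and the enantiomeric hydroxy ketone F10. Acylation of the racemic alcohol with (1S)-camphanic chloride (4-(dimethylamino)pyridine, pyridine) gives the camphanate of 10 F11 and the camphanate of the enantiomer F12, which are separated by chromatography or crystallisation. LiOH in aqueous THF releases 10 from F11.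

Step 10. What may go wrong: slow acylation of the axial, neopentyl-type 9-OH, giving time for migration of the neighbouring phosphonoacetyl group or for Z-to-E isomerisation of the activated angelate. The fallback sets out from 15 and comes back at 18. The 9-OH is esterified with the small, reactive 2-[bis(2,2,2-trifluoroethoxy)phosphoryl]propanoic acid (N,N'-dicyclohexylcarbodiimide, 4-(dimethylamino)pyridine) to give the mixed bis-phosphonate F13. Still–Gennari olefination (KN(SiMe3)2, 1.0 equiv, 18-crown-6, THF, −78 °C; acetaldehyde) then builds the Z-configured 2-methylbut-2-enoate on O9 and gives 18; the more acidic trifluoroethyl phosphonate should be deprotonated selectively over the diethyl phosphonoacetate.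

Further compounds
F1 | step 12 | 8α-diazoacetate of diol 13 | C=C[C@]1(C)[C@H](O)[C@H](OC(=O)C=[N+]=[N-])C[C@@H](O[Si](CC)(CC)CC)[C@H]1C(C)=C
F2 | step 12 | 9α-angelate 8α-diazoacetate | C=C[C@]1(C)[C@H](OC(=O)/C(C)=C\C)[C@H](OC(=O)C=[N+]=[N-])C[C@@H](O[Si](CC)(CC)CC)[C@H]1C(C)=C
F3 | step 12 | saturated trans-fused 8α,12-olide (C11 = CH2) | C=C[C@]1(C)[C@H](OC(=O)/C(C)=C\C)[C@@H]2OC(=O)C[C@H]2[C@@H](O[Si](CC)(CC)CC)[C@H]1C(C)=C
F4 | step 12 | 11-(dimethylaminomethyl) lactone (Mannich base) | C=C[C@]1(C)[C@H](OC(=O)/C(C)=C\C)[C@@H]2OC(=O)C(CN(C)C)[C@H]2[C@@H](O[Si](CC)(CC)CC)[C@H]1C(C)=C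
F5 | step 12 | methiodide of F4 | C=C[C@]1(C)[C@H](OC(=O)/C(C)=C\C)[C@@H]2OC(=O)C(C[N+](C)(C)C)[C@H]2[C@@H](O[Si](CC)(CC)CC)[C@H]1C(C)=C.[I-]
F6 | step 2 | enantiomer of 5 | CC1=C(O[Si](C)(C)C)CCC2(OCCO2)[C@@H]1C(C)=C
F7 | step 2 | enantiomer of 7 | O=S(CC[C@@]1(C)C(=O)CCC2(OCCO2)[C@@H]1C(C)=C)c1ccccc1
F8 | step 2 | enantiomer of 8 | C=C[C@@]1(C)C(=O)CCC2(OCCO2)[C@@H]1C(C)=C
F9 | step 2 | enantiomer of 9 | C=C[C@@]1(C)C(=O)CCC(=O)[C@@H]1C(C)=C
F10 | step 2 | enantiomer of 10 | C=C[C@@]1(C)C(=O)CC[C@H](O)[C@@H]1C(C)=C
F11 | step 2 | (1S)-camphanate of 10 | C=C[C@]1(C)C(=O)CC[C@@H](OC(=O)[C@@]23CC[C@@](C)(C(=O)O2)C3(C)C)[C@H]1C(C)=C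
F12 | step 2 | (1S)-camphanate of the enantiomer of 10 | C=C[C@@]1(C)C(=O)CC[C@H](OC(=O)[C@@]23CC[C@@](C)(C(=O)O2)C3(C)C)[C@@H]1C(C)=C
F13 | step 10 | 9α-O-{2-[bis(2,2,2-trifluoroethoxy)phosphoryl]propanoyl} 8α-O-(diethylphosphonoacetyl) diester | C=C[C@]1(C)[C@H](OC(=O)C(C)P(=O)(OCC(F)(F)F)OCC(F)(F)F)[C@H](OC(=O)CP(=O)(OCC)OCC)C[C@@H](O[Si](CC)(CC)CC)[C@H]1C(C)=C
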